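Azulene numbering is used (C3 carbinol, C4 ester carbon, C8a quaternary). Ring B hides a cyclohepta-1,4-diene. With C4 raised to a ketone enol ether (C3a=C4) and C5=C6 shifted to C6=C7, C5 is the apex of a cis-divinylcyclopropane. The key step adds a rhodium vinylcarbenoid (C6–C7–C8, an ester standing in for the C6 methyl) to the 2-silyloxydiene C5=C4–C3a=C8a. Cyclopropanation and Cope rearrangement make C5–C6 and the hindered C8–C8a bond in one operation. The diene (ring A with C3) maps carbon for carbon onto (S)-terpinen-4-ol. Later the ester becomes CH3 and the alkene slides into conjugation as C5=C6.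

Key step: step 8

Assumption 1: (S)-(+)-terpinen-4-ol is taken as enantiopure chiral-pool material; scalemic lots would be enriched before use.
Assumption 2: the S-prolinate catalyst is taken to be the enantiomer whose facial preference gives (1S,2R)-11; if its sense were the opposite, its mirror image would be used.

Step 1
Reactants: 1 (S)-(+)-terpinen-4-ol
Product: 2 (3S)-3-hydroxy-6-oxo-3-(propan-2-yl)heptanal
Conditions: O3, CH2Cl2, −78 °C; then Me2S, −78 °C to rt
Reagents that add atoms: ozone, [O-][O+]=O
Why: Ozonolysis with reductive work-up cleaves the only C=C bond and leaves the tertiary carbinol centre (later C3) untouched.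

Step 2
Reactants: 2 (3S)-3-hydroxy-6-oxo-3-(propan-2-yl)heptanal
Product: 3 (5R)-5-hydroxy-2-methyl-5-(propan-2-yl)cyclopent-1-ene-1-carbaldehyde
Conditions: dibenzylammonium trifluoroacetate (0.2 equiv), toluene, rt to 50 °C
Reagents that add atoms: none
Why: Amine-salt-catalysed intramolecular aldol condensation (5-enolexo), in which the aldehyde enamine attacks the methyl ketone and loss of water gives the conjugated cyclopentenecarbaldehyde without touching the stereocentre.

Step 3
Reactants: 3 (5R)-5-hydroxy-2-methyl-5-(propan-2-yl)cyclopent-1-ene-1-carbaldehyde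
Product: 4 1-[(5R)-5-hydroxy-2-methyl-5-(propan-2-yl)cyclopent-1-en-1-yl]ethan-1-ol
Conditions: MeMgBr (2.3 equiv), THF, −78 °C to 0 °C
Reagents that add atoms: methylmagnesium bromide, C[Mg]Br
Why: Grignard 1,2-addition to the enal brings in C5, and the new carbinol centre need not be controlled because the next step removes it.

Step 4
Reactants: 4 1-[(5R)-5-hydroxy-2-methyl-5-(propan-2-yl)cyclopent-1-en-1-yl]ethan-1-ol
Product: 5 1-[(5R)-5-hydroxy-2-methyl-5-(propan-2-yl)cyclopent-1-en-1-yl]ethan-1-one
Conditions: Dess–Martin periodinane, CH2Cl2, 0 °C to rt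
Reagents that add atoms: none
Why: Dess–Martin oxidation converts the secondary allylic alcohol into the methyl ketone while the tertiary alcohol cannot be oxidised.

Step 5
Reactants: 5 1-[(5R)-5-hydroxy-2-methyl-5-(propan-2-yl)cyclopent-1-en-1-yl]ethan-1-one
Product: 6 (5R)-2-methyl-5-(propan-2-yl)-5-(triethylsilyloxy)-1-[1-(triethylsilyloxy)ethenyl]cyclopent-1-ene
Conditions: Et3SiOTf (2.6 equiv), Et3N, CH2Cl2, −78 °C to 0 °C
Reagents that add atoms: triethylsilyl trifluoromethanesulfonate, CC[Si](CC)(CC)OS(=O)(=O)C(F)(F)F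
Why: Soft enolisation with silyl triflate and amine removes the most accessible acetyl proton to give the cross-conjugated 2-silyloxydiene, and the same reagent caps the tertiary alcohol.

Step 6
Reactants: 7 ethyl diazoacetate; 8 acetaldehyde
Product: 9 ethyl 2-diazo-3-hydroxybutanoate
Conditions: DBU (0.1 equiv), MeCN, rt
Reagents that add atoms: none
Why: Base-catalysed aldol-type addition of the diazo ester carbon to the aldehyde gives the racemic carbinol, whose centre is lost in the next step.

Step 7
Reactants: 9 ethyl 2-diazo-3-hydroxybutanoate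
Product: 10 ethyl 2-diazobut-3-enoate
Conditions: POCl3, Et3N, CH2Cl2, 0 °C; used at once as a hexane solution
Reagents that add atoms: none
Why: Activation of the hydroxyl as a dichlorophosphate and E2 elimination is the standard dehydration route to vinyldiazoacetates.

Step 8
Reactants: 6 (5R)-2-methyl-5-(propan-2-yl)-5-(triethylsilyloxy)-1-[1-(triethylsilyloxy)ethenyl]cyclopent-1-ene; 10 ethyl 2-diazobut-3-enoate
Product: 12 ethyl (3R,8aR)-8a-methyl-3-(propan-2-yl)-3,4-bis(triethylsilyloxy)-1,2,3,5,8,8a-hexahydroazulene-6-carboxylate, via cis-divinylcyclopropane 11 (not isolated)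
Conditions: Rh2(S-DOSP)4, dirhodium tetrakis[(S)-N-(4-dodecylbenzenesulfonyl)prolinate] (1 mol %), hexane, −40 °C, slow addition of 10; then 60 °C
Reagents that add atoms: none
Why: The divalent-rhodium catalyst turns 10 into a donor/acceptor vinylcarbenoid that adds in a concerted asynchronous [2+1] fashion to the terminal, most electron-rich C=C of 6 (the enol ether CH2=C), making C5–C6 and a sacrificial C4–C6 bond in cis-divinylcyclopropane 11. Compound 11 then undergoes a [3,3]-sigmatropic (Cope) shift through the only productive endo boat transition state, which breaks C4–C6, makes C8–C8a and leaves the C3a=C4 silyl enol ether and the C6=C7 enoate; this formal [4+3] cycloaddition is the known tandem cyclopropanation/Cope rearrangement of rhodium vinylcarbenoids with dienes, established for 2-silyloxydienes and for diene termini that become quaternary. Ring closures: the three-membered ring closes by carbene [2+1] addition, and ring B (seven-membered) closes by ring expansion of that cyclopropane in the sigmatropic step. The one new permanent stereocentre, C8a, is dictated by the configuration of C4 in 11, because in the boat only one face of the C3a=C8a alkene can reach the vinyl terminus, and that configuration is set by the chiral prolinate ligands (reagent control), so the bias of the C3 substituents need not be relied on. Three selectivities are needed: site (terminal enol ether over the tetrasubstituted ring alkene, secured by sterics and electronics), carbene-carbon over vinylogous attack (hydrocarbon solvent, electron-rich carboxylate catalyst) and cis over trans cyclopropane (the cyclopentenyl group lies on the side of the carbenoid vinyl group, away from the ester). Any trans isomer should be funnelled into 12 during the heating phase by reversible homolysis of the donor/acceptor-substituted C4–C6 bond.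

Step 9
Reactants: 12 ethyl (3R,8aR)-8a-methyl-3-(propan-2-yl)-3,4-bis(triethylsilyloxy)-1,2,3,5,8,8a-hexahydroazulene-6-carboxylate
Product: 13 [(3R,8aR)-8a-methyl-3-(propan-2-yl)-3,4-bis(triethylsilyloxy)-1,2,3,5,8,8a-hexahydroazulen-6-yl]methanol
Conditions: iBu2AlH (2.5 equiv), CH2Cl2, −78 °C; aq. Rochelle salt
Reagents that add atoms: none
Why: Hydride 1,2-reduction of the enoate gives the allylic alcohol, and both silyl ethers tolerate the reagent and the mildly basic work-up.

Step 10
Reactants: 13 [(3R,8aR)-8a-methyl-3-(propan-2-yl)-3,4-bis(triethylsilyloxy)-1,2,3,5,8,8a-hexahydroazulen-6-yl]methanol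
Product: 15 (3R,8aR)-6,8a-dimethyl-3-(propan-2-yl)-3,4-bis(triethylsilyloxy)-1,2,3,5,8,8a-hexahydroazulene, via allylic sulfate 14 (not isolated)
Conditions: SO3·pyridine, THF, 0 °C; then LiAlH4, 0 °C to rt
Reagents that add atoms: sulfur trioxide pyridine complex, O=S(=O)=O.c1ccncc1 (its SO3 stays only in 14)
Why: Sulfation followed by SN2 hydride displacement of the allylic sulfate turns CH2OH into the C6 methyl group, and any allylically transposed exocyclic alkene converges on the same enone in step 11.

Step 11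
Reactants: 15 (3R,8aR)-6,8a-dimethyl-3-(propan-2-yl)-3,4-bis(triethylsilyloxy)-1,2,3,5,8,8a-hexahydroazulene
Product: 17 (3R,3aR,8aS)-3-hydroxy-6,8a-dimethyl-3-(propan-2-yl)-2,3,3a,7,8,8a-hexahydroazulen-4(1H)-one, via unconjugated enone 16 (not isolated)
Conditions: HF·pyridine, THF, 0 °C to rt; then DBU (0.3 equiv), CH2Cl2, rt
Reagents that add atoms: none
Why: Fluoride desilylation frees the ketone and the carbinol, base-mediated isomerisation through the dienolate moves the alkene into conjugation as C5=C6, and reversible enolisation lets C3a settle in the trans-fused form with the C4 carbonyl trans to the isopropyl group and hydrogen-bonded to the C3 hydroxyl.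

Step 12
Reactants: 17 (3R,3aR,8aS)-3-hydroxy-6,8a-dimethyl-3-(propan-2-yl)-2,3,3a,7,8,8a-hexahydroazulen-4(1H)-one
Product: 18 (3R,3aS,4S,8aS)-6,8a-dimethyl-3-(propan-2-yl)-1,2,3,3a,4,7,8,8a-octahydroazulene-3,4-diol
Conditions: Me4NBH(OAc)3, MeCN/AcOH, −30 °C
Reagents that add atoms: none
Why: In this Evans–Saksena reduction the C3 hydroxyl binds boron and hydride is delivered intramolecularly to the face of the C4 carbonyl on which that hydroxyl stands, which gives the 1,3-anti diol (4S) by clean 1,2-reduction.

Step 13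
Reactants: 18 (3R,3aS,4S,8aS)-6,8a-dimethyl-3-(propan-2-yl)-1,2,3,3a,4,7,8,8a-octahydroazulene-3,4-diol; 19 4-methoxybenzoyl chloride
Product: 20 (3R,3aS,4S,8aS)-3-hydroxy-6,8a-dimethyl-3-(propan-2-yl)-1,2,3,3a,4,7,8,8a-octahydroazulen-4-yl 4-methoxybenzoate
Conditions: Et3N, DMAP (0.1 equiv), CH2Cl2, 0 °C to rt
Reagents that add atoms: none
Why: DMAP-catalysed acylation takes the secondary allylic alcohol only, because the tertiary C3 hydroxyl next to the isopropyl group is too hindered to react.

Compound list
1 | (S)-(+)-terpinen-4-ol, (1S)-4-methyl-1-(propan-2-yl)cyclohex-3-en-1-ol | CC1=CC[C@](O)(C(C)C)CC1 | starting material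
2 | (3S)-3-hydroxy-6-oxo-3-(propan-2-yl)heptanal | O=CC[C@](O)(C(C)C)CCC(C)=O | intermediate
3 | (5R)-5-hydroxy-2-methyl-5-(propan-2-yl)cyclopent-1-ene-1-carbaldehyde | CC1=C(C=O)[C@](O)(C(C)C)CC1 | intermediate
4 | 1-[(5R)-5-hydroxy-2-methyl-5-(propan-2-yl)cyclopent-1-en-1-yl]ethan-1-ol (both epimers at the new carbinol carbon) | CC1=C(C(C)O)[C@](O)(C(C)C)CC1 | intermediate
5 | 1-[(5R)-5-hydroxy-2-methyl-5-(propan-2-yl)cyclopent-1-en-1-yl]ethan-1-one | CC1=C(C(C)=O)[C@](O)(C(C)C)CC1 | intermediate
6 | (5R)-2-methyl-5-(propan-2-yl)-5-(triethylsilyloxy)-1-[1-(triethylsilyloxy)ethenyl]cyclopent-1-ene | CC1=C(C(=C)O[Si](CC)(CC)CC)[C@](O[Si](CC)(CC)CC)(C(C)C)CC1 | intermediate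
7 | ethyl diazoacetate | CCOC(=O)C=[N+]=[N-] | starting material
8 | acetaldehyde | CC=O | starting material
9 | ethyl 2-diazo-3-hydroxybutanoate (racemic) | CCOC(=O)C(=[N+]=[N-])C(C)O | intermediate
10 | ethyl 2-diazobut-3-enoate | CCOC(=O)C(=[N+]=[N-])C=C | intermediate
11 | ethyl (1S,2R)-1-ethenyl-2-[(5R)-2-methyl-5-(propan-2-yl)-5-(triethylsilyloxy)cyclopent-1-en-1-yl]-2-(triethylsilyloxy)cyclopropane-1-carboxylate (ethenyl and cyclopentenyl cis) | C=C[C@@]1(C(=O)OCC)C[C@@]1(O[Si](CC)(CC)CC)C2=C(C)CC[C@@]2(O[Si](CC)(CC)CC)C(C)C | intermediate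
12 | ethyl (3R,8aR)-8a-methyl-3-(propan-2-yl)-3,4-bis(triethylsilyloxy)-1,2,3,5,8,8a-hexahydroazulene-6-carboxylate | CCOC(=O)C1=CC[C@@]2(C)CC[C@@](O[Si](CC)(CC)CC)(C(C)C)C2=C(O[Si](CC)(CC)CC)C1 | intermediate
13 | [(3R,8aR)-8a-methyl-3-(propan-2-yl)-3,4-bis(triethylsilyloxy)-1,2,3,5,8,8a-hexahydroazulen-6-yl]methanol | OCC1=CC[C@@]2(C)CC[C@@](O[Si](CC)(CC)CC)(C(C)C)C2=C(O[Si](CC)(CC)CC)C1 | intermediate
14 | hydrogen sulfate of 13 (pyridinium salt in the flask) | OS(=O)(=O)OCC1=CC[C@@]2(C)CC[C@@](O[Si](CC)(CC)CC)(C(C)C)C2=C(O[Si](CC)(CC)CC)C1 | intermediate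
15 | (3R,8aR)-6,8a-dimethyl-3-(propan-2-yl)-3,4-bis(triethylsilyloxy)-1,2,3,5,8,8a-hexahydroazulene | CC1=CC[C@@]2(C)CC[C@@](O[Si](CC)(CC)CC)(C(C)C)C2=C(O[Si](CC)(CC)CC)C1 | intermediate
16 | (3R,8aR)-3-hydroxy-6,8a-dimethyl-3-(propan-2-yl)-2,3,3a,5,8,8a-hexahydroazulen-4(1H)-one (C3a not yet settled) | O=C1CC(C)=CC[C@@]2(C)CC[C@@](O)(C(C)C)C12 | intermediate
17 | (3R,3aR,8aS)-3-hydroxy-6,8a-dimethyl-3-(propan-2-yl)-2,3,3a,7,8,8a-hexahydroazulen-4(1H)-one | O=C1C=C(C)CC[C@@]2(C)CC[C@@](O)(C(C)C)[C@H]12 | intermediate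
18 | (3R,3aS,4S,8aS)-6,8a-dimethyl-3-(propan-2-yl)-1,2,3,3a,4,7,8,8a-octahydroazulene-3,4-diol | O[C@H]1C=C(C)CC[C@@]2(C)CC[C@@](O)(C(C)C)[C@H]12 | intermediate
19 | 4-methoxybenzoyl chloride | COc1ccc(cc1)C(=O)Cl | starting material
20 | (3R,3aS,4S,8aS)-3-hydroxy-6,8a-dimethyl-3-(propan-2-yl)-1,2,3,3a,4,7,8,8a-octahydroazulen-4-yl 4-methoxybenzoate | COc1ccc(C(=O)O[C@H]2C=C(C)CC[C@@]3(C)CC[C@@](O)(C(C)C)[C@H]23)cc1 | target

Total step count: 13. Longest linear sequence: 11 (steps 1–5 and 8–13).

Steps most likely to fail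

1. Step 8. The ligand sphere and the C3 substituents may oppose each other, so that facial selectivity in the cyclopropanation erodes. The polarised enol ether may attack the vinyl terminus of the carbenoid instead of the carbene carbon. The Cope shift may also stall at the fully substituted C8a terminus. The fallback sets out from 6 and returns at 17. It is an anionic [3+4] annulation driven by a Brook rearrangement, which makes the same two bonds without a metal carbene. MeLi cleaves the enol silyl ether of 6 to the lithium enolate F1. At −80 °C in THF this adds to the carbonyl group of 1-[tert-butyl(dimethyl)silyl]prop-2-en-1-one F2 (from allyl alcohol by silylation, retro-Brook rearrangement and oxidation). Silyl migration from carbon to oxygen then gives a carbanion that closes onto the ketone, and the cis-divinylcyclopropanolate rearranges (anionic oxy-Cope) to the 6-silyloxy ketone F3. CsF and PhNTf2 convert it into the vinylogous triflate F4. Me2CuLi exchanges triflate for methyl by addition–elimination to give the silyl-protected enone F5, and HF·pyridine frees 17.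

2. Step 2. Under amine catalysis the β-hydroxy aldehyde may eliminate water from the carbinol or cleave by retro-aldol reaction. Hemiketal formation between the carbinol and the ketone may also slow the ring closure. The fallback sets out from 1 and returns at 6, and it masks the carbinol before the ring is cut. Et3SiOTf and 2,6-lutidine give the silyl ether F6, and ozonolysis with Me2S work-up gives the silyloxy keto aldehyde F7, which can neither form a hemiketal nor undergo retro-aldol cleavage. The amine salt closes it to the protected enal F8. MeMgBr gives the alcohol F9, Dess–Martin oxidation gives the protected ketone F10, and Et3SiOTf/Et3N converts this into 6.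

3. Step 12. The crowded tertiary hydroxyl may fail to bind boron, so that undirected hydride attack from the opposite face takes over. The fallback sets out from 17 and returns at 20, and it accepts that face and corrects it during esterification. NaBH4 with CeCl3·7H2O in MeOH (Luche reduction) gives the C4 epimer of the diol F11. A Mitsunobu reaction (PPh3, DIAD, 4-methoxybenzoic acid) then inverts C4 while installing the ester, giving 20 directly.

Further compounds
F1 | step 8 | lithium 1-[(5R)-2-methyl-5-(propan-2-yl)-5-(triethylsilyloxy)cyclopent-1-en-1-yl]ethenolate | CC1=C(C(=C)[O-])[C@](O[Si](CC)(CC)CC)(C(C)C)CC1.[Li+]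
F2 | step 8 | 1-[tert-butyl(dimethyl)silyl]prop-2-en-1-one | C=CC(=O)[Si](C)(C)C(C)(C)C
F3 | step 8 | (3R,3aR,8aR)-6-[tert-butyl(dimethyl)silyloxy]-8a-methyl-3-(propan-2-yl)-3-(triethylsilyloxy)-2,3,3a,5,8,8a-hexahydroazulen-4(1H)-one | O=C1CC(O[Si](C)(C)C(C)(C)C)=CC[C@@]2(C)CC[C@@](O[Si](CC)(CC)CC)(C(C)C)[C@H]12
F4 | step 8 | 8a-methyl-4-oxo-3-(propan-2-yl)-3-(triethylsilyloxy)-1,2,3,3a,4,7,8,8a-octahydroazulen-6-yl trifluoromethanesulfonate (configuration as in 17) | O=C1C=C(OS(=O)(=O)C(F)(F)F)CC[C@@]2(C)CC[C@@](O[Si](CC)(CC)CC)(C(C)C)[C@H]12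
F5 | step 8 | (3R,3aR,8aS)-6,8a-dimethyl-3-(propan-2-yl)-3-(triethylsilyloxy)-2,3,3a,7,8,8a-hexahydroazulen-4(1H)-one | O=C1C=C(C)CC[C@@]2(C)CC[C@@](O[Si](CC)(CC)CC)(C(C)C)[C@H]12
F6 | step 2 | triethyl{[(1S)-4-methyl-1-(propan-2-yl)cyclohex-3-en-1-yl]oxy}silane | CC1=CC[C@](O[Si](CC)(CC)CC)(C(C)C)CC1
F7 | step 2 | (3S)-6-oxo-3-(propan-2-yl)-3-(triethylsilyloxy)heptanal | O=CC[C@](O[Si](CC)(CC)CC)(C(C)C)CCC(C)=O
F8 | step 2 | (5R)-2-methyl-5-(propan-2-yl)-5-(triethylsilyloxy)cyclopent-1-ene-1-carbaldehyde | CC1=C(C=O)[C@](O[Si](CC)(CC)CC)(C(C)C)CC1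
F9 | step 2 | 1-[(5R)-2-methyl-5-(propan-2-yl)-5-(triethylsilyloxy)cyclopent-1-en-1-yl]ethan-1-ol (both carbinol epimers) | CC1=C(C(C)O)[C@](O[Si](CC)(CC)CC)(C(C)C)CC1
F10 | step 2 | 1-[(5R)-2-methyl-5-(propan-2-yl)-5-(triethylsilyloxy)cyclopent-1-en-1-yl]ethan-1-one | CC1=C(C(C)=O)[C@](O[Si](CC)(CC)CC)(C(C)C)CC1
F11 | step 12 | (3R,3aS,4R,8aS)-6,8a-dimethyl-3-(propan-2-yl)-1,2,3,3a,4,7,8,8a-octahydroazulene-3,4-diol | O[C@@H]1C=C(C)CC[C@@]2(C)CC[C@@](O)(C(C)C)[C@H]12
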